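**Retrosynthetic overview**
- The target comes from its bis(allyl ether), which comes from partial reduction of a dihydronaphthalene-fused butyrolactone (C=O on C3, OCH2 on C2).
- Ring B (the dihydronaphthalene carbocycle) is closed by intramolecular Friedel–Crafts attack of ring A on a benzylic cation in an (E)-α-arylidene butyrolactone; this sets C1 trans to C2.
- The arylidene unit comes from an aldol condensation of the β-substituted butyrolactone enolate with O-allyl syringaldehyde.
- The butyrolactone and its stereocentre (future C2) come from an Evans syn-aldol of an (S)-4-benzyloxazolidinone succinate imide with the same aldehyde (key C–C bond), then imide reduction and lactonization.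
- Ring order: butyrolactone first, carbocyclic ring B second, lactone opened last. Both aryl rings derive from syringaldehyde.

Assumption and numbering: the target is handled as the open hydroxy-aldehyde drawn in the SMILES (1,2-trans; C1 = aryl-bearing carbon, S; C2 = CH2OH-bearing carbon, R; C3 = CHO-bearing carbon; C4 = vinylic CH; ring A = fused arene, ring B = new carbocycle, ring C = pendant aryl).

**Step 1**
Reactants: 1 syringaldehyde (4-hydroxy-3,5-dimethoxybenzaldehyde)
Product: 2 4-(allyloxy)-3,5-dimethoxybenzaldehyde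
Conditions: allyl bromide, K2CO3, DMF, 60 °C
Reagents that add atoms: allyl bromide, C=CCBr
Why: Williamson O-alkylation (SN2) of the phenoxide gives an allyl ether that survives every later acid, base and hydride step and can be removed at the end without touching an enal.

**Step 2**
Reactants: 3 4-tert-butoxy-4-oxobutanoic acid (mono-tert-butyl succinate); 4 (4S)-4-benzyl-1,3-oxazolidin-2-one
Product: 6 tert-butyl 4-[(4S)-4-benzyl-2-oxo-1,3-oxazolidin-3-yl]-4-oxobutanoate, via mixed pivalic anhydride 5 (not isolated)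
Conditions: PivCl, Et3N, THF, −20 °C; then LiCl, 4, −20 °C → rt
Reagents that add atoms: none
Why: N-acylation of the oxazolidinone through a mixed anhydride, which is attacked at its less hindered (succinyl) carbonyl.

**Step 3**
Reactants: 6 tert-butyl 4-[(4S)-4-benzyl-2-oxo-1,3-oxazolidin-3-yl]-4-oxobutanoate; 2 4-(allyloxy)-3,5-dimethoxybenzaldehyde
Product: 9 tert-butyl (3S,4S)-4-[4-(allyloxy)-3,5-dimethoxyphenyl]-3-[(4S)-4-benzyl-2-oxo-1,3-oxazolidine-3-carbonyl]-4-hydroxybutanoate, via boron Z-enolate 7 (not isolated), via boron aldolate 8 (not isolated)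
Conditions: Bu2BOTf, iPr2NEt, CH2Cl2, 0 °C; 2, −78 → 0 °C; then H2O2, MeOH, aq. NaH2PO4/Na2HPO4 (pH 7), 0 °C
Reagents that add atoms: none
Why: Evans syn-aldol (key step): the Z-boron enolate of the imide reacts through a Zimmerman–Traxler chair on the face opposite the benzyl group of the (S)-auxiliary, joining the two fragments and setting the future C2 in the required sense, while the tert-butyl ester is neither enolized nor lactonized.

**Step 4**
Reactants: 9 syn-aldol adduct
Product: 10 tert-butyl (3S,4S)-4-[4-(allyloxy)-3,5-dimethoxyphenyl]-3-[(4S)-4-benzyl-2-oxo-1,3-oxazolidine-3-carbonyl]-4-(tert-butyldimethylsilyloxy)butanoate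
Conditions: TBSOTf, 2,6-lutidine, CH2Cl2, −78 °C
Reagents that add atoms: tert-butyldimethylsilyl triflate (TBSOTf), CC(C)(C)[Si](C)(C)OS(=O)(=O)C(F)(F)F
Why: O-silylation of the benzylic alcohol blocks retro-aldol and lactonization through this oxygen and turns it into the leaving group for the later ring closure.

**Step 5**
Reactants: 10 silylated aldol adduct
Product: 11 tert-butyl (3R,4S)-4-[4-(allyloxy)-3,5-dimethoxyphenyl]-4-(tert-butyldimethylsilyloxy)-3-(hydroxymethyl)butanoate
Conditions: LiBH4, MeOH (1.5 equiv), THF, 0 °C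
Reagents that add atoms: none
Why: Reductive cleavage of the N-acyl oxazolidinone, whose activated exocyclic carbonyl is reduced by LiBH4 far faster than the tert-butyl ester; the stereocentre is not touched (the descriptor changes only through CIP priorities).

**Step 6**
Reactants: 11 hydroxy tert-butyl ester
Product: 12 (4R)-4-[(S)-[4-(allyloxy)-3,5-dimethoxyphenyl](tert-butyldimethylsilyloxy)methyl]oxolan-2-one
Conditions: camphorsulfonic acid (10 mol%), CH2Cl2, rt
Reagents that add atoms: none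
Why: Acid-catalysed lactonization (intramolecular transesterification, five-membered ring) ties the C2 hydroxymethyl group and the C3 carboxyl carbon into one butyrolactone.

**Step 7**
Reactants: 12 butyrolactone; 2 4-(allyloxy)-3,5-dimethoxybenzaldehyde
Product: 14 (3S,4R)-3-[[4-(allyloxy)-3,5-dimethoxyphenyl](hydroxy)methyl]-4-[(S)-[4-(allyloxy)-3,5-dimethoxyphenyl](tert-butyldimethylsilyloxy)methyl]oxolan-2-one (3,4-trans; carbinol epimers), via lithium enolate 13 (not isolated)
Conditions: LiN(SiMe3)2, THF, −78 °C; 2, −78 °C; AcOH quench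
Reagents that add atoms: none
Why: Intermolecular aldol addition of the lactone lithium enolate to the non-enolizable aldehyde anti to the C4 substituent; the new carbinol configuration is irrelevant because it is eliminated in the next step.

**Step 8**
Reactants: 14 β-hydroxy lactone
Product: 16 (3E,4R)-3-[4-(allyloxy)-3,5-dimethoxybenzylidene]-4-[(S)-[4-(allyloxy)-3,5-dimethoxyphenyl](tert-butyldimethylsilyloxy)methyl]oxolan-2-one, via mesylate 15 (not isolated)
Conditions: MsCl, Et3N, CH2Cl2, 0 °C; then DBU, 0 °C → rt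
Reagents that add atoms: none
Why: Mesylation then E1cB elimination completes the aldol condensation and gives the favoured E-arylidene lactone, in which ring A sits cis to C4 as the ring closure needs; the C4–H is not acidic, so the stereocentre is safe.

**Step 9**
Reactants: 16 E-arylidene lactone
Product: 18 (3aR,4S)-6-(allyloxy)-4-[4-(allyloxy)-3,5-dimethoxyphenyl]-5,7-dimethoxy-3a,4-dihydronaphtho[2,3-c]furan-1(3H)-one, via benzylic cation 17 (not isolated)
Conditions: TFA/CH2Cl2 (1:9), 0 °C → rt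
Reagents that add atoms: none
Why: Ionization of the benzylic silyl ether and intramolecular Friedel–Crafts alkylation of ring A (ortho and para to its methoxy groups) closes six-membered ring B, with ring C entering anti to the lactone CH2 on the neighbouring stereocentre to give the 1,2-trans product (C1 = S).

**Step 10**
Reactants: 18 dihydronaphthalene lactone
Product: 20 (3R,4S)-6-(allyloxy)-4-[4-(allyloxy)-3,5-dimethoxyphenyl]-3-(hydroxymethyl)-5,7-dimethoxy-3,4-dihydronaphthalene-2-carbaldehyde, via lactol 19 (not isolated)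
Conditions: iBu2AlH (1.2 equiv), CH2Cl2, −78 °C; MeOH, then aq. potassium sodium tartrate
Reagents that add atoms: none
Why: Partial lactone reduction stops at the tetrahedral aluminium lactolate at −78 °C, and the lactol freed on work-up opens to the conjugated hydroxy-enal.

**Step 11**
Reactants: 20 bis(allyl ether) hydroxy-enal
Product: 21 (3R,4S)-6-hydroxy-4-(4-hydroxy-3,5-dimethoxyphenyl)-3-(hydroxymethyl)-5,7-dimethoxy-3,4-dihydronaphthalene-2-carbaldehyde (target)
Conditions: Pd(PPh3)4 (5 mol%), p-toluenesulfinic acid (2.5 equiv), CH2Cl2, rt, argon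
Reagents that add atoms: none
Why: Tsuji–Trost-type deallylation: zerovalent palladium ionizes both aryl allyl ethers to π-allyl complexes that the sulfinic acid captures, freeing the phenols under non-basic, non-reducing conditions that leave the enal, the alkene and both stereocentres alone.

**Compound list**
1 | syringaldehyde (4-hydroxy-3,5-dimethoxybenzaldehyde) | COc1cc(C=O)cc(OC)c1O | starting material
2 | 4-(allyloxy)-3,5-dimethoxybenzaldehyde | COc1cc(C=O)cc(OC)c1OCC=C | intermediate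
3 | 4-tert-butoxy-4-oxobutanoic acid (mono-tert-butyl succinate) | CC(C)(C)OC(=O)CCC(=O)O | starting material
4 | (4S)-4-benzyl-1,3-oxazolidin-2-one | O=C1N[C@@H](Cc2ccccc2)CO1 | starting material
5 | 4-tert-butoxy-4-oxobutanoic pivalic anhydride | CC(C)(C)OC(=O)CCC(=O)OC(=O)C(C)(C)C | intermediate
6 | tert-butyl 4-[(4S)-4-benzyl-2-oxo-1,3-oxazolidin-3-yl]-4-oxobutanoate | CC(C)(C)OC(=O)CCC(=O)N1[C@@H](Cc2ccccc2)COC1=O | intermediate
7 | Z-dibutylboron enolate of 6 | CC(C)(C)OC(=O)C/C=C(\OB(CCCC)CCCC)N1[C@@H](Cc2ccccc2)COC1=O | intermediate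
8 | dibutylboron aldolate of 9 | CC(C)(C)OC(=O)C[C@@H]([C@H](OB(CCCC)CCCC)c1cc(OC)c(OCC=C)c(OC)c1)C(=O)N1[C@@H](Cc2ccccc2)COC1=O | intermediate
9 | tert-butyl (3S,4S)-4-[4-(allyloxy)-3,5-dimethoxyphenyl]-3-[(4S)-4-benzyl-2-oxo-1,3-oxazolidine-3-carbonyl]-4-hydroxybutanoate | CC(C)(C)OC(=O)C[C@@H]([C@H](O)c1cc(OC)c(OCC=C)c(OC)c1)C(=O)N1[C@@H](Cc2ccccc2)COC1=O | intermediate
10 | tert-butyl (3S,4S)-4-[4-(allyloxy)-3,5-dimethoxyphenyl]-3-[(4S)-4-benzyl-2-oxo-1,3-oxazolidine-3-carbonyl]-4-(tert-butyldimethylsilyloxy)butanoate | CC(C)(C)OC(=O)C[C@@H]([C@H](O[Si](C)(C)C(C)(C)C)c1cc(OC)c(OCC=C)c(OC)c1)C(=O)N1[C@@H](Cc2ccccc2)COC1=O | intermediate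
11 | tert-butyl (3R,4S)-4-[4-(allyloxy)-3,5-dimethoxyphenyl]-4-(tert-butyldimethylsilyloxy)-3-(hydroxymethyl)butanoate | CC(C)(C)OC(=O)C[C@@H]([C@H](O[Si](C)(C)C(C)(C)C)c1cc(OC)c(OCC=C)c(OC)c1)CO | intermediate
12 | (4R)-4-[(S)-[4-(allyloxy)-3,5-dimethoxyphenyl](tert-butyldimethylsilyloxy)methyl]oxolan-2-one | O=C1C[C@@H]([C@H](O[Si](C)(C)C(C)(C)C)c2cc(OC)c(OCC=C)c(OC)c2)CO1 | intermediate
13 | lithium enolate of 12 | [Li]OC1=C[C@@H]([C@H](O[Si](C)(C)C(C)(C)C)c2cc(OC)c(OCC=C)c(OC)c2)CO1 | intermediate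
14 | (3S,4R)-3-[[4-(allyloxy)-3,5-dimethoxyphenyl](hydroxy)methyl]-4-[(S)-[4-(allyloxy)-3,5-dimethoxyphenyl](tert-butyldimethylsilyloxy)methyl]oxolan-2-one (carbinol epimers) | O=C1OC[C@H]([C@H](O[Si](C)(C)C(C)(C)C)c2cc(OC)c(OCC=C)c(OC)c2)[C@H]1C(O)c3cc(OC)c(OCC=C)c(OC)c3 | intermediate
15 | methanesulfonate of 14 | O=C1OC[C@H]([C@H](O[Si](C)(C)C(C)(C)C)c2cc(OC)c(OCC=C)c(OC)c2)[C@H]1C(OS(C)(=O)=O)c3cc(OC)c(OCC=C)c(OC)c3 | intermediate
16 | (3E,4R)-3-[4-(allyloxy)-3,5-dimethoxybenzylidene]-4-[(S)-[4-(allyloxy)-3,5-dimethoxyphenyl](tert-butyldimethylsilyloxy)methyl]oxolan-2-one | O=C1OC[C@H]([C@H](O[Si](C)(C)C(C)(C)C)c2cc(OC)c(OCC=C)c(OC)c2)/C1=C\c3cc(OC)c(OCC=C)c(OC)c3 | intermediate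
17 | benzylic cation formed from 16 by loss of the silyloxy group | O=C1OC[C@H]([CH+]c2cc(OC)c(OCC=C)c(OC)c2)/C1=C\c3cc(OC)c(OCC=C)c(OC)c3 | intermediate
18 | (3aR,4S)-6-(allyloxy)-4-[4-(allyloxy)-3,5-dimethoxyphenyl]-5,7-dimethoxy-3a,4-dihydronaphtho[2,3-c]furan-1(3H)-one | COc1cc([C@H]2c3c(cc(OC)c(OCC=C)c3OC)C=C4C(=O)OC[C@H]24)cc(OC)c1OCC=C | intermediate
19 | (3aR,4S)-6-(allyloxy)-4-[4-(allyloxy)-3,5-dimethoxyphenyl]-5,7-dimethoxy-1,3,3a,4-tetrahydronaphtho[2,3-c]furan-1-ol (lactol, anomer mixture; held as its aluminium alkoxide until work-up) | COc1cc([C@H]2c3c(cc(OC)c(OCC=C)c3OC)C=C4C(O)OC[C@H]24)cc(OC)c1OCC=C | intermediate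
20 | (3R,4S)-6-(allyloxy)-4-[4-(allyloxy)-3,5-dimethoxyphenyl]-3-(hydroxymethyl)-5,7-dimethoxy-3,4-dihydronaphthalene-2-carbaldehyde | COc1cc([C@H]2c3c(cc(OC)c(OCC=C)c3OC)C=C(C=O)[C@@H]2CO)cc(OC)c1OCC=C | intermediate
21 | (3R,4S)-6-hydroxy-4-(4-hydroxy-3,5-dimethoxyphenyl)-3-(hydroxymethyl)-5,7-dimethoxy-3,4-dihydronaphthalene-2-carbaldehyde | COc1cc([C@H]2c3c(cc(OC)c(O)c3OC)C=C(C=O)[C@@H]2CO)cc(OC)c1O | target

**Step count and risks**
Total steps: 11. Longest linear sequence: 10 steps (steps 2 to 11 from 3 and 4; equally step 1 followed by steps 3 to 11 from 1).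

Most likely to fail:

- **Step 6** (acid lactonization next to an acid-sensitive, electron-rich benzylic silyl ether). The fallback sets out from 9 and comes back at 12, changing the order so that the silyl ether never meets the acid. Compound 9 is reduced with LiBH4/MeOH in THF at 0 °C to the diol ester tert-butyl (3R,4S)-4-[4-(allyloxy)-3,5-dimethoxyphenyl]-4-hydroxy-3-(hydroxymethyl)butanoate F1. Camphorsulfonic acid in CH2Cl2 then closes the faster-reacting primary hydroxyl onto the ester to give the hydroxy lactone (4R)-4-[(S)-[4-(allyloxy)-3,5-dimethoxyphenyl](hydroxy)methyl]oxolan-2-one F2; any γ-aryl lactone isomer is removed by chromatography. Silylation with TBSCl and imidazole in DMF gives 12.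

- **Step 9** (cationic ring closure: incomplete ionization, elimination, or poor trans selectivity). The fallback sets out from 16 and comes back at 18, replacing the cation by a para-quinone methide. Both allyl ethers of 16 are removed with Pd(PPh3)4 and p-toluenesulfinic acid to give the bis-phenol (3E,4R)-4-[(S)-(tert-butyldimethylsilyloxy)(4-hydroxy-3,5-dimethoxyphenyl)methyl]-3-(4-hydroxy-3,5-dimethoxybenzylidene)oxolan-2-one F3. With the para-hydroxyl free, very mild acid (AcOH or 1% TFA in CH2Cl2, 0 °C) expels the silyloxy group to give the para-quinone methide (3E,4R)-4-[(3,5-dimethoxy-4-oxocyclohexa-2,5-dien-1-ylidene)methyl]-3-(4-hydroxy-3,5-dimethoxybenzylidene)oxolan-2-one F4, which is not isolated. It is attacked by ring A to give the bis-phenol lactone (3aR,4S)-6-hydroxy-4-(4-hydroxy-3,5-dimethoxyphenyl)-5,7-dimethoxy-3a,4-dihydronaphtho[2,3-c]furan-1(3H)-one F5. Re-allylation with allyl bromide and K2CO3 in DMF under argon returns 18.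

- **Step 10** (partial reduction may over-reduce or stall). The fallback sets out from 18 and comes back at 20 by over-reducing and re-oxidizing selectively. Excess iBu2AlH (4 equiv, CH2Cl2, −78 → 0 °C) gives the diol [(1S,2R)-7-(allyloxy)-1-[4-(allyloxy)-3,5-dimethoxyphenyl]-6,8-dimethoxy-1,2-dihydronaphthalene-2,3-diyl]dimethanol F6. Activated MnO2 in CH2Cl2 at rt, stopped as soon as the diol is consumed, oxidizes only the allylic (cinnamyl-type) alcohol and gives 20. The saturated primary alcohol is left because the open enal form is favoured over the lactol.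

**Further compounds**
F1 | step 6 | tert-butyl (3R,4S)-4-[4-(allyloxy)-3,5-dimethoxyphenyl]-4-hydroxy-3-(hydroxymethyl)butanoate | CC(C)(C)OC(=O)C[C@@H]([C@H](O)c1cc(OC)c(OCC=C)c(OC)c1)CO
F2 | step 6 | (4R)-4-[(S)-[4-(allyloxy)-3,5-dimethoxyphenyl](hydroxy)methyl]oxolan-2-one | O=C1C[C@@H]([C@H](O)c2cc(OC)c(OCC=C)c(OC)c2)CO1
F3 | step 9 | (3E,4R)-4-[(S)-(tert-butyldimethylsilyloxy)(4-hydroxy-3,5-dimethoxyphenyl)methyl]-3-(4-hydroxy-3,5-dimethoxybenzylidene)oxolan-2-one | O=C1OC[C@H]([C@H](O[Si](C)(C)C(C)(C)C)c2cc(OC)c(O)c(OC)c2)/C1=C\c3cc(OC)c(O)c(OC)c3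
F4 | step 9 | (3E,4R)-4-[(3,5-dimethoxy-4-oxocyclohexa-2,5-dien-1-ylidene)methyl]-3-(4-hydroxy-3,5-dimethoxybenzylidene)oxolan-2-one | O=C1OC[C@H](C=C2C=C(OC)C(=O)C(OC)=C2)/C1=C\c3cc(OC)c(O)c(OC)c3
F5 | step 9 | (3aR,4S)-6-hydroxy-4-(4-hydroxy-3,5-dimethoxyphenyl)-5,7-dimethoxy-3a,4-dihydronaphtho[2,3-c]furan-1(3H)-one | COc1cc([C@H]2c3c(cc(OC)c(O)c3OC)C=C4C(=O)OC[C@H]24)cc(OC)c1O
F6 | step 10 | [(1S,2R)-7-(allyloxy)-1-[4-(allyloxy)-3,5-dimethoxyphenyl]-6,8-dimethoxy-1,2-dihydronaphthalene-2,3-diyl]dimethanol | COc1cc([C@H]2c3c(cc(OC)c(OCC=C)c3OC)C=C(CO)[C@@H]2CO)cc(OC)c1OCC=C
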